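**Retrosynthetic overview**
1. Target 20 comes from catechol 19 by double O-methylation, and 19 from aryl boronate 18 by oxidation of the C7–B bond.
2. Key disconnection: ring A is cut at C5–C6, C7–C8 and C8–C8a into pyranonyl methoxycarbene chromium complex 15, ethynylboronate 16 and one CO ligand. The feature used is that ring A carries oxygens at C5 and C8 para to each other with a third oxygen at C7 beside C8, and that its C4a–C8a edge is the C3=C2 double bond of a 2-aryl-4-pyranone already holding O1, the C4 carbonyl and ring B.
3. Carbene 15 comes from pyranone-3-carbonyl chloride 11 and Cr(CO)6 through an acylchromate; 11 comes from tert-butyl ester 9.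
4. Ring C is made by acylating enaminone 6 with aroyl chloride 4 and closing with acid; 4 comes from 1,2,3,4-tetramethoxybenzene 1 by lithiation and carboxylation.
5. Ring order: ring B is bought, ring C is formed in step 4, ring A in step 8.

Key step: step 8

**Remarks on the chemistry**
- The tert-butyl ester is used so that the ester can be removed by acid; hydroxide would attack C2 of the 4-pyranone.
- Carbene 15 is drawn as the pentacarbonyl complex. If one CO is lost to chelation by the pyranone C4 oxygen, the tetracarbonyl chelate should enter step 8 in the same way.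
- In the SMILES of the chromium compounds each CO ligand is written Cr=C=O, and arene complex 17 is written with its Cr(CO)3 fragment as a separate component.

**Route**

Step 1
Reactants: 1 1,2,3,4-tetramethoxybenzene
Product: 3 2,3,4,5-tetramethoxybenzoic acid, via aryllithium 2 (not isolated)
Conditions: n-BuLi (1.2 equiv), TMEDA, THF, 0 °C to rt; CO2, −78 °C to rt; aq HCl
Reagents that add atoms: carbon dioxide, O=C=O
Why: Directed ortho-metalation, in which the two ring hydrogens of 1 are equivalent and each lies ortho to a methoxy group, so lithiation and carboxylation of aryllithium 2 should give acid 3 as a single regioisomer.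

Step 2
Reactants: 3 2,3,4,5-tetramethoxybenzoic acid
Product: 4 2,3,4,5-tetramethoxybenzoyl chloride
Conditions: (COCl)2 (1.2 equiv), DMF (cat.), CH2Cl2, 0 °C to rt; concentrate, use crude
Reagents that add atoms: oxalyl chloride, O=C(Cl)C(=O)Cl
Why: Standard acid chloride formation through the chloroiminium salt from oxalyl chloride and catalytic DMF, which gives only gaseous by-products and leaves the aryl methyl ethers alone.

Step 3
Reactants: 5 tert-butyl acetoacetate
Product: 6 tert-butyl 2-[(dimethylamino)methylidene]-3-oxobutanoate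
Conditions: Me2NCH(OMe)2 (1.2 equiv), toluene, rt to 50 °C; concentrate
Reagents that add atoms: N,N-dimethylformamide dimethyl acetal, COC(OC)N(C)C
Why: Knoevenagel-type condensation of the active methylene of the β-keto ester with the amide acetal, driven by loss of methanol, is a standard entry to 2-(aminomethylene)-1,3-dicarbonyl compounds.

Step 4
Reactants: 6 tert-butyl 2-[(dimethylamino)methylidene]-3-oxobutanoate; 4 2,3,4,5-tetramethoxybenzoyl chloride
Product: 9 tert-butyl 4-oxo-6-(2,3,4,5-tetramethoxyphenyl)-4H-pyran-3-carboxylate, via lithium enolate 7 (not isolated), via acylated enaminone 8 (not isolated)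
Conditions: LiN(SiMe3)2 (2.2 equiv), THF, −78 °C, 6 and 4 added together, to 0 °C; then 1 M HCl, Et2O, rt, short contact
Reagents that add atoms: none
Why: Enaminone anion acylation followed by cyclisation, in which the acetyl methyl group is the only acidic site of 6, its enolate 7 is C-acylated by 4 while the second equivalent of base takes up the more acidic diketone 8, and on acidification the aryl ketone enol adds to the aminomethylene carbon and expels dimethylamine to close the 4-pyranone ring C.

Step 5
Reactants: 9 tert-butyl 4-oxo-6-(2,3,4,5-tetramethoxyphenyl)-4H-pyran-3-carboxylate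
Product: 10 4-oxo-6-(2,3,4,5-tetramethoxyphenyl)-4H-pyran-3-carboxylic acid
Conditions: CF3CO2H, CH2Cl2 (1:2), rt; evaporate with toluene
Reagents that add atoms: none
Why: Acidolysis of the tert-butyl ester by ionisation to the tert-butyl cation releases the acid without any nucleophilic base, so the pyranone ring and the methyl ethers should survive.

Step 6
Reactants: 10 4-oxo-6-(2,3,4,5-tetramethoxyphenyl)-4H-pyran-3-carboxylic acid
Product: 11 4-oxo-6-(2,3,4,5-tetramethoxyphenyl)-4H-pyran-3-carbonyl chloride
Conditions: (COCl)2 (1.1 equiv), DMF (cat.), CH2Cl2, 0 °C to rt; concentrate, use at once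
Reagents that add atoms: oxalyl chloride, O=C(Cl)C(=O)Cl
Why: Acid chloride formation as in step 2, a conversion that is routine for 4-oxo-4H-chromene-3-carboxylic acids, the benzo analogues of 10.

Step 7
Reactants: 11 4-oxo-6-(2,3,4,5-tetramethoxyphenyl)-4H-pyran-3-carbonyl chloride; 12 chromium hexacarbonyl
Product: 15 pentacarbonyl[methoxy(4-oxo-6-(2,3,4,5-tetramethoxyphenyl)-4H-pyran-3-yl)methylidene]chromium, via Na2Cr(CO)5 13 (not isolated), via sodium acylchromate 14 (not isolated)
Conditions: Cr(CO)6, sodium naphthalenide NaC10H8 (2.1 equiv), THF, −78 to 0 °C; 11, THF, −78 to 0 °C; then Me3OBF4 (1.05 equiv), CH2Cl2, 0 °C; rapid chromatography under argon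
Reagents that add atoms: trimethyloxonium tetrafluoroborate, C[O+](C)C.F[B-](F)(F)F
Why: Semmelhack–Hegedus synthesis of Fischer carbene complexes, in which reduction of Cr(CO)6 gives the pentacarbonylchromate dianion 13, acylation at chromium by the acid chloride gives acylchromate 14, and one equivalent of the oxonium salt methylates the anionic acyl oxygen in preference to the far less nucleophilic neutral pyranone carbonyl.

Step 8
Reactants: 15 pentacarbonyl[methoxy(4-oxo-6-(2,3,4,5-tetramethoxyphenyl)-4H-pyran-3-yl)methylidene]chromium; 16 2-ethynyl-4,4,5,5-tetramethyl-1,3,2-dioxaborolane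
Product: 18 8-hydroxy-5-methoxy-7-(4,4,5,5-tetramethyl-1,3,2-dioxaborolan-2-yl)-2-(2,3,4,5-tetramethoxyphenyl)-4H-chromen-4-one, via tricarbonylchromium arene complex 17 (not isolated)
Conditions: 16 (2 equiv), THF (0.05 M), 45 °C, argon; then air, EtOAc, rt; filtration through silica
Reagents that add atoms: none
Why: Proposed new method: loss of one CO ligand (or opening of a chelate with the pyranone carbonyl) frees a site for the alkyne, which inserts into the Cr=C bond so that its CH carbon bonds to the carbene carbon (C5–C6) and the boryl carbon becomes the new carbene centre; CO insertion there (C7–C8) gives a chromium-bound vinylketene whose ketene carbon closes onto pyranone C2 by six-electron electrocyclisation (C8–C8a), and tautomerisation of the cyclohexadienone gives the phenol on Cr(CO)3, which air removes. The closest known reaction is the Dötz benzannulation of alkenyl(alkoxy)carbene chromium complexes with alkynylboronates, which gives ortho-boryl hydroquinone monoethers; what has not been shown is the electron-poor, oxygen-substituted C2=C3 bond of a 4-pyranone serving as the alkenyl part. Ring A thus closes by electrocyclisation of the metal-bound dienylketene, and no stereocentre is formed. The step needs the insertion regiochemistry that puts boron next to C8, which the size of the pinacolboronate against hydrogen and the usual behaviour of alkynylboronates should secure. It also needs phenol formation to outrun cyclopentannulation and furan formation, for which the methoxy donor on the carbene carbon, the cis-fixed ring alkene with a free hydrogen at C2, and a coordinating solvent at moderate temperature are the favourable settings. The oxygen pattern follows by construction, since the carbene methoxy becomes the C5 ether, the inserted CO becomes the C8 hydroxyl and O1 comes in with the pyranone.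

Step 9
Reactants: 18 8-hydroxy-5-methoxy-7-(4,4,5,5-tetramethyl-1,3,2-dioxaborolan-2-yl)-2-(2,3,4,5-tetramethoxyphenyl)-4H-chromen-4-one
Product: 19 7,8-dihydroxy-5-methoxy-2-(2,3,4,5-tetramethoxyphenyl)-4H-chromen-4-one
Conditions: 30% aq H2O2, NaHCO3, THF/H2O, 0 °C to rt, argon; aq Na2S2O3, then dilute HCl
Reagents that add atoms: hydrogen peroxide, OO
Why: Oxidation of the aryl pinacolboronate by hydroperoxide goes through the boron ate complex and 1,2-migration of the aryl group from boron to oxygen at the same ring carbon, and hydrolysis of the borate gives the C7 phenol under buffered conditions that the flavone should tolerate.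

Step 10
Reactants: 19 7,8-dihydroxy-5-methoxy-2-(2,3,4,5-tetramethoxyphenyl)-4H-chromen-4-one
Product: 20 5,7,8-trimethoxy-2-(2,3,4,5-tetramethoxyphenyl)-4H-chromen-4-one
Conditions: MeI (excess), K2CO3, acetone, reflux, argon
Reagents that add atoms: iodomethane, CI
Why: Williamson ether synthesis, in which both phenoxides of the catechol are alkylated by excess iodomethane, the usual last step for polymethoxyflavones, with no chelated 5-hydroxyl present to resist methylation.

**Compound list**
1 | 1,2,3,4-tetramethoxybenzene | COc1ccc(OC)c(OC)c1OC | starting material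
2 | (2,3,4,5-tetramethoxyphenyl)lithium | [Li]c1cc(OC)c(OC)c(OC)c1OC | intermediate (not isolated)
3 | 2,3,4,5-tetramethoxybenzoic acid | COc1cc(C(=O)O)c(OC)c(OC)c1OC | intermediate
4 | 2,3,4,5-tetramethoxybenzoyl chloride | COc1cc(C(Cl)=O)c(OC)c(OC)c1OC | intermediate
5 | tert-butyl acetoacetate | CC(=O)CC(=O)OC(C)(C)C | starting material
6 | tert-butyl 2-[(dimethylamino)methylidene]-3-oxobutanoate | CC(=O)C(=CN(C)C)C(=O)OC(C)(C)C | intermediate
7 | lithium enolate of 6 (deprotonated at the acetyl methyl group) | [Li]OC(=C)C(=CN(C)C)C(=O)OC(C)(C)C | intermediate (not isolated)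
8 | tert-butyl 2-[(dimethylamino)methylidene]-3,5-dioxo-5-(2,3,4,5-tetramethoxyphenyl)pentanoate (present as its lithium enolate until acidified) | CN(C)C=C(C(=O)OC(C)(C)C)C(=O)CC(=O)c1cc(OC)c(OC)c(OC)c1OC | intermediate (not isolated)
9 | tert-butyl 4-oxo-6-(2,3,4,5-tetramethoxyphenyl)-4H-pyran-3-carboxylate | COc1cc(-c2cc(=O)c(C(=O)OC(C)(C)C)co2)c(OC)c(OC)c1OC | intermediate
10 | 4-oxo-6-(2,3,4,5-tetramethoxyphenyl)-4H-pyran-3-carboxylic acid | COc1cc(-c2cc(=O)c(C(=O)O)co2)c(OC)c(OC)c1OC | intermediate
11 | 4-oxo-6-(2,3,4,5-tetramethoxyphenyl)-4H-pyran-3-carbonyl chloride | COc1cc(-c2cc(=O)c(C(Cl)=O)co2)c(OC)c(OC)c1OC | intermediate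
12 | chromium hexacarbonyl | O=C=[Cr](=C=O)(=C=O)(=C=O)(=C=O)=C=O | starting material
13 | disodium pentacarbonylchromate, Na2Cr(CO)5 | [Na+].[Na+].O=C=[Cr-2](=C=O)(=C=O)(=C=O)=C=O | intermediate (not isolated)
14 | sodium pentacarbonyl[4-oxo-6-(2,3,4,5-tetramethoxyphenyl)-4H-pyran-3-carbonyl]chromate | [Na+].O=C(c1coc(-c2cc(OC)c(OC)c(OC)c2OC)cc1=O)[Cr-](=C=O)(=C=O)(=C=O)(=C=O)=C=O | intermediate (not isolated)
15 | pentacarbonyl[methoxy(4-oxo-6-(2,3,4,5-tetramethoxyphenyl)-4H-pyran-3-yl)methylidene]chromium | COC(c1coc(-c2cc(OC)c(OC)c(OC)c2OC)cc1=O)=[Cr](=C=O)(=C=O)(=C=O)(=C=O)=C=O | intermediate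
16 | 2-ethynyl-4,4,5,5-tetramethyl-1,3,2-dioxaborolane | C#CB1OC(C)(C)C(C)(C)O1 | starting material
17 | tricarbonylchromium complex of 18, bound η6 to ring A | COc1cc(B2OC(C)(C)C(C)(C)O2)c(O)c2oc(-c3cc(OC)c(OC)c(OC)c3OC)cc(=O)c12.O=C=[Cr](=C=O)=C=O | intermediate (not isolated)
18 | 8-hydroxy-5-methoxy-7-(4,4,5,5-tetramethyl-1,3,2-dioxaborolan-2-yl)-2-(2,3,4,5-tetramethoxyphenyl)-4H-chromen-4-one | COc1cc(B2OC(C)(C)C(C)(C)O2)c(O)c2oc(-c3cc(OC)c(OC)c(OC)c3OC)cc(=O)c12 | intermediate
19 | 7,8-dihydroxy-5-methoxy-2-(2,3,4,5-tetramethoxyphenyl)-4H-chromen-4-one | COc1cc(O)c(O)c2oc(-c3cc(OC)c(OC)c(OC)c3OC)cc(=O)c12 | intermediate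
20 | 5,7,8-trimethoxy-2-(2,3,4,5-tetramethoxyphenyl)-4H-chromen-4-one | COc1cc(-c2cc(=O)c3c(OC)cc(OC)c(OC)c3o2)c(OC)c(OC)c1OC | target

**Step count**
Total: 10 steps. Longest linear sequence: 9 steps (steps 1, 2 and 4 to 10, from 1,2,3,4-tetramethoxybenzene).

**Steps most likely to fail**

Step 8. After alkyne insertion the pyranone C4 oxygen may add to the new carbene carbon, the ring may close without CO insertion, the alkyne may insert the other way round, or the electron-poor alkene may cyclise so slowly that the complex decomposes first. The fallback uses the established Baker–Venkataraman flavone synthesis; it sets out from acid chloride 4 and comes back at target 20. Acid chloride 4 would be esterified in pyridine with the commercially available phenol 1-(2-hydroxy-3,4,6-trimethoxyphenyl)ethan-1-one F1 as the ring A building block. This should give 2-acetyl-3,5,6-trimethoxyphenyl 2,3,4,5-tetramethoxybenzoate F2 as the aryl ester. Acyl transfer with KOH in pyridine at 50 °C should give 1-(2-hydroxy-3,4,6-trimethoxyphenyl)-3-(2,3,4,5-tetramethoxyphenyl)propane-1,3-dione F3 as the diketone, and cyclodehydration with catalytic H2SO4 in AcOH at 60 °C should give 20.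

Step 7. The strongly reducing chromate dianion may transfer an electron to the pyranone or add at its C2 instead of substituting at the acyl chloride, and the oxonium salt may methylate the pyranone carbonyl. The fallback gives up the carbene and uses the chalcone route; it sets out from 1 and comes back at target 20. Rieche formylation of 1 (Cl2CHOMe, TiCl4, CH2Cl2, 0 °C) at one of its two equivalent free ring positions would give 2,3,4,5-tetramethoxybenzaldehyde F4 as the aldehyde. Claisen–Schmidt condensation of it with 1-(2-hydroxy-3,4,6-trimethoxyphenyl)ethan-1-one F1 as the ketone partner (KOH, EtOH, rt) would give (E)-1-(2-hydroxy-3,4,6-trimethoxyphenyl)-3-(2,3,4,5-tetramethoxyphenyl)prop-2-en-1-one F5 as the chalcone. Oxidative cyclisation with catalytic I2 in DMSO at 120 °C should then give 20.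

Step 9. The electron-rich catechol may be over-oxidised by peroxide or air in base, and the boronate may be lost by protodeboronation. The fallback changes the order so that no free catechol is formed; it sets out from 18 and comes back at target 20. The C8 hydroxyl of 18 would first be methylated (MeI, K2CO3, acetone) to 5,8-dimethoxy-7-(4,4,5,5-tetramethyl-1,3,2-dioxaborolan-2-yl)-2-(2,3,4,5-tetramethoxyphenyl)-4H-chromen-4-one F6 as the boronate ether. Oxidation with NaBO3·4H2O in THF/H2O would give the monophenol 7-hydroxy-5,8-dimethoxy-2-(2,3,4,5-tetramethoxyphenyl)-4H-chromen-4-one F7 in place of the catechol, and a final methylation (MeI, K2CO3, acetone) gives 20.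

**Further compounds**
F1 | step 8 | 1-(2-hydroxy-3,4,6-trimethoxyphenyl)ethan-1-one | CC(=O)c1c(O)c(OC)c(OC)cc1OC
F2 | step 8 | 2-acetyl-3,5,6-trimethoxyphenyl 2,3,4,5-tetramethoxybenzoate | CC(=O)c1c(OC(=O)c2cc(OC)c(OC)c(OC)c2OC)c(OC)c(OC)cc1OC
F3 | step 8 | 1-(2-hydroxy-3,4,6-trimethoxyphenyl)-3-(2,3,4,5-tetramethoxyphenyl)propane-1,3-dione | COc1cc(OC)c(C(=O)CC(=O)c2cc(OC)c(OC)c(OC)c2OC)c(O)c1OC
F4 | step 7 | 2,3,4,5-tetramethoxybenzaldehyde | COc1cc(C=O)c(OC)c(OC)c1OC
F5 | step 7 | (E)-1-(2-hydroxy-3,4,6-trimethoxyphenyl)-3-(2,3,4,5-tetramethoxyphenyl)prop-2-en-1-one | COc1cc(OC)c(C(=O)/C=C/c2cc(OC)c(OC)c(OC)c2OC)c(O)c1OC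
F6 | step 9 | 5,8-dimethoxy-7-(4,4,5,5-tetramethyl-1,3,2-dioxaborolan-2-yl)-2-(2,3,4,5-tetramethoxyphenyl)-4H-chromen-4-one | COc1cc(B2OC(C)(C)C(C)(C)O2)c(OC)c2oc(-c3cc(OC)c(OC)c(OC)c3OC)cc(=O)c12
F7 | step 9 | 7-hydroxy-5,8-dimethoxy-2-(2,3,4,5-tetramethoxyphenyl)-4H-chromen-4-one | COc1cc(O)c(OC)c2oc(-c3cc(OC)c(OC)c(OC)c3OC)cc(=O)c12
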